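Retrosynthetic cuts, in order: the three O–benzyl bonds of a tribenzyl ether; C8–C(=O) and (O=)C–CH2 of the side chain (back to a C8 bromide, CO and a 2-arylethylborane); O1–C2 and O1–C8a of the lactone (back to a 3-phenylindan-1-one); C7–Br; C1–C2 of the indanone (hydroacylation); the aryl–alkenyl bond (Suzuki–Miyaura).
Enabling feature: O1 is the only atom between the acyl carbon C2 and the aromatic carbon C8a of ring A. Removing it joins C2 to C8a and leaves a five-membered aryl ketone in which C3 is C4 of the target and C4, C6 and C7 are C5, C7 and C8 of ring A; such a ketone takes oxygen back on its aryl side.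
Forward order: ring A is bought as 3,5-bis(benzyloxy)benzaldehyde, whose formyl carbon already sits meta to both oxygens, where no Friedel–Crafts acylation could place it. The five-membered carbocycle closes first, bromine marks C7, oxygen insertion expands the carbocycle to the lactone ring, the dihydrochalcone chain is joined, and the phenols are released last.
Stereochemistry: the only stereocentre, C4 (R), is set as C3 of the indanone by the BINAP–rhodium catalyst in the hydroacylation and is a spectator in every later step.
Benzyl ethers are used instead of methyl ethers because C4a is flanked by both O1 and the C5 oxygen. A Lewis-acidic or basic end game could open the lactone and let it re-close on the C5 phenol (6-acyl isomer); neutral hydrogenolysis avoids that opening.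

Key step: step 5

Assumption: the (R)-BINAP complex is taken to give the (3R)-indanone, by analogy with the sense of induction in simpler 2-(alk-1-en-2-yl)benzaldehydes. The bromine atom of 6 allows a check by anomalous dispersion, and if 5 proves to be (3S), the equally available (S)-BINAP is used and nothing else changes.

Step 1
Reactants: 1 3,5-bis(benzyloxy)benzaldehyde
Product: 2 2-bromo-3,5-bis(benzyloxy)benzaldehyde
Conditions: NBS (1.0 equiv), MeCN, 0 °C to rt, dark
Reagents that add atoms: N-bromosuccinimide, O=C1CCC(=O)N1Br
Why: Electrophilic aromatic bromination: both benzyloxy groups direct to C2 (ortho to one, para to the other), the position between them is more crowded, and the first bromine slows a second substitution, as is the rule for 3,5-dialkoxybenzaldehydes.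

Step 2
Reactants: 2 2-bromo-3,5-bis(benzyloxy)benzaldehyde; 3 1-phenylvinylboronic acid pinacol ester
Product: 4 3,5-bis(benzyloxy)-2-(1-phenylethenyl)benzaldehyde
Conditions: Pd(OAc)2 (3 mol %), SPhos (6 mol %), K3PO4 (2 equiv), toluene–H2O 10:1, 90 °C
Reagents that add atoms: none
Why: Suzuki–Miyaura coupling: the ortho formyl group speeds insertion of zerovalent palladium into the C–Br bond, and the bulky, electron-rich biaryl phosphine copes with the two ortho substituents and the alpha-branched alkenyl boronate; no stereocentre is formed.

Step 3
Reactants: 4 3,5-bis(benzyloxy)-2-(1-phenylethenyl)benzaldehyde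
Product: 5 (3R)-4,6-bis(benzyloxy)-3-phenylindan-1-one
Conditions: [Rh(nbd)((R)-BINAP)]ClO4 (5 mol %), H2 then Ar purge (gives [Rh((R)-BINAP)]ClO4), CH2Cl2, rt
Reagents that add atoms: none
Why: Enantioselective intramolecular alkene hydroacylation, established for 2-(alk-1-en-2-yl)benzaldehydes: cationic monovalent rhodium inserts into the formyl C–H bond, the bound 1,1-disubstituted alkene inserts into Rh–H so that hydrogen goes to the diaryl-substituted carbon, and reductive elimination from the six-membered acyl rhodacycle makes C1–C2; the C2-symmetric BINAP pocket selects the alkene face in the hydride transfer and so sets C3 as (R).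

Step 4
Reactants: 5 (3R)-4,6-bis(benzyloxy)-3-phenylindan-1-one
Product: 6 (3R)-7-bromo-4,6-bis(benzyloxy)-3-phenylindan-1-one
Conditions: NBS (1.05 equiv), MeCN, 0 °C to rt, dark
Reagents that add atoms: N-bromosuccinimide, O=C1CCC(=O)N1Br
Why: Electrophilic aromatic bromination: C7 is para to the C4 and ortho to the C6 benzyloxy group, whereas C5 lies between both ethers and is further screened because the C3 phenyl group turns the C4 benzyl group towards it, the same preference that sends a second bromine to C6 of 2-substituted 3,5-dialkoxybenzaldehydes; polar, dark conditions keep the reagent away from C2 and the benzylic C–H bonds, and C3 is not touched.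

Step 5
Reactants: 6 (3R)-7-bromo-4,6-bis(benzyloxy)-3-phenylindan-1-one
Product: 8 (4R)-8-bromo-5,7-bis(benzyloxy)-4-phenylchroman-2-one, via Criegee adduct 7 (not isolated)
Conditions: mCPBA (2.5 equiv), TsOH·H2O (0.5 equiv), CH2Cl2, 0 °C to rt, dark
Reagents that add atoms: 3-chloroperoxybenzoic acid (mCPBA), O=C(OO)c1cccc(Cl)c1
Why: The acid-activated C1 carbonyl takes up the peracid to give the tetrahedral Criegee adduct 7, which already holds the future O1–C2 bond; the C1–C7a bond then stands antiperiplanar to the O–O bond and C7a shifts to the near oxygen as 3-chlorobenzoate leaves, which makes O1–C8a. The closest known reaction is the Baeyer–Villiger oxidation of 3-aryl-1-indanones to 4-aryl-3,4-dihydrocoumarins with mCPBA and a sulfonic acid, which proceeds by aryl migration. The six-membered lactone ring arises by one-atom expansion of the five-membered ketone through this 1,2-shift and not by cyclisation of an open chain. No stereocentre is created: the hemiperketal carbon of 7 returns to sp2, and C3 of 6, which is not enolisable and lies outside the migrating bond, becomes C4 of 8 with its (R) configuration intact. The step needs migration of the aryl carbon C7a rather than of the C2 methylene group, and this is secured by the ability of the sp2 carbon to share the developing positive charge with the ring; both benzyloxy groups are meta to C7a and cost only a small inductive penalty, the alkyl branch at C3a offsets the bromine, and acid catalysis in place of a bicarbonate buffer makes up for the slower addition beside the bromine. Bromine is the placeholder of choice at C7 because an acyl chain there would itself suffer oxygen insertion through its ortho,para-dialkoxyaryl group, an iodide would be oxidised to trivalent iodine and a boronate to a phenol, while the C–Br bond, the benzyl ethers and the carbonyl-deactivated ring should ignore mCPBA.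

Step 6
Reactants: 8 (4R)-8-bromo-5,7-bis(benzyloxy)-4-phenylchroman-2-one; 9 4-(benzyloxy)styrene
Product: 11 (4R)-5,7-bis(benzyloxy)-8-{3-[4-(benzyloxy)phenyl]propanoyl}-4-phenylchroman-2-one, via alkylborane 10 (not isolated)
Conditions: 9 (1.6 equiv), 9-BBN-H (1.5 equiv), THF, 0 °C to rt; then 8, Pd(OAc)2 (5 mol %), di(1-adamantyl)-n-butylphosphine (10 mol %), K3PO4 (2 equiv), CO (5 bar), THF–toluene, 80 °C
Reagents that add atoms: carbon monoxide, [C-]#[O+]; 9-borabicyclo[3.3.1]nonane (its atoms stay only in 10), B1C2CCCC1CCC2
Why: Hydroboration followed by carbonylative B-alkyl Suzuki–Miyaura coupling: 9-BBN-H places boron on the terminal carbon of the styrene, zerovalent palladium carrying the bulky, electron-rich phosphine inserts into C8–Br, CO insertion into the crowded, electron-rich aryl–palladium bond outruns direct alkyl transfer, and the phosphate-activated borane hands its primary alkyl group to the acyl palladium species for reductive elimination; the styrene is kept in slight excess so that no B–H bond meets the lactone, and an opened lactone could here re-close only on O1 during a work-up at pH 3–4 because the C5 oxygen is still benzylated.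

Step 7
Reactants: 11 (4R)-5,7-bis(benzyloxy)-8-{3-[4-(benzyloxy)phenyl]propanoyl}-4-phenylchroman-2-one
Product: 12 (4R)-5,7-dihydroxy-8-[3-(4-hydroxyphenyl)propanoyl]-4-phenylchroman-2-one (target)
Conditions: H2 (1 atm), 10% Pd/C, EtOAc, rt
Reagents that add atoms: none
Why: Catalytic hydrogenolysis of aryl benzyl ethers, the standard release of dihydrochalcone phenols: the neutral, non-nucleophilic medium keeps the lactone closed so that the freed C5 phenol cannot take over the acyl group, the hydrogen-bonded aryl ketone resists reduction, and C4 carries no hydrogenolysable bond, so its configuration is kept.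

Compound list
1 | 3,5-bis(benzyloxy)benzaldehyde | O=Cc1cc(OCc2ccccc2)cc(OCc2ccccc2)c1 | starting material
2 | 2-bromo-3,5-bis(benzyloxy)benzaldehyde | O=Cc1cc(OCc2ccccc2)cc(OCc2ccccc2)c1Br | intermediate
3 | 1-phenylvinylboronic acid pinacol ester | C=C(c1ccccc1)B1OC(C)(C)C(C)(C)O1 | starting material
4 | 3,5-bis(benzyloxy)-2-(1-phenylethenyl)benzaldehyde | O=Cc1cc(OCc2ccccc2)cc(OCc2ccccc2)c1C(=C)c1ccccc1 | intermediate
5 | (3R)-4,6-bis(benzyloxy)-3-phenylindan-1-one | O=C1C[C@H](c2ccccc2)c2c(OCc3ccccc3)cc(OCc3ccccc3)cc21 | intermediate
6 | (3R)-7-bromo-4,6-bis(benzyloxy)-3-phenylindan-1-one | O=C1C[C@H](c2ccccc2)c2c(OCc3ccccc3)cc(OCc3ccccc3)c(Br)c21 | intermediate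
7 | (3R)-7-bromo-4,6-bis(benzyloxy)-1-hydroxy-3-phenylindan-1-yl 3-chloroperoxybenzoate (Criegee adduct, either configuration at C1) | OC1(OOC(=O)c2cccc(Cl)c2)C[C@H](c2ccccc2)c2c(OCc3ccccc3)cc(OCc3ccccc3)c(Br)c21 | intermediate
8 | (4R)-8-bromo-5,7-bis(benzyloxy)-4-phenylchroman-2-one | O=C1C[C@H](c2ccccc2)c2c(OCc3ccccc3)cc(OCc3ccccc3)c(Br)c2O1 | intermediate
9 | 4-(benzyloxy)styrene | C=Cc1ccc(OCc2ccccc2)cc1 | starting material
10 | 9-{2-[4-(benzyloxy)phenyl]ethyl}-9-borabicyclo[3.3.1]nonane | C(Cc1ccc(OCc2ccccc2)cc1)B1C2CCCC1CCC2 | intermediate
11 | (4R)-5,7-bis(benzyloxy)-8-{3-[4-(benzyloxy)phenyl]propanoyl}-4-phenylchroman-2-one | O=C1C[C@H](c2ccccc2)c2c(OCc3ccccc3)cc(OCc3ccccc3)c(C(=O)CCc3ccc(OCc4ccccc4)cc3)c2O1 | intermediate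
12 | (4R)-5,7-dihydroxy-8-[3-(4-hydroxyphenyl)propanoyl]-4-phenylchroman-2-one | O=C1C[C@H](c2ccccc2)c2c(O)cc(O)c(C(=O)CCc3ccc(O)cc3)c2O1 | target

Total step count: 7. Longest linear sequence: 7 steps (1 to 12); the hydroboration of 9 runs in the pot of step 6.

Steps most likely to fail

Step 6. Insertion of palladium into the C8–Br bond, which lies between two oxygen substituents on an electron-rich ring, may be too slow under CO. Uncarbonylated alkyl transfer, protodebromination, phosphate-induced lactone opening, or enolate-driven acyl transfer from O1 to the alpha-carbon of the new ketone (Baker–Venkataraman manifold) may also consume material. The fallback sets out from 8 and comes back at 11; it reverses the polarity and needs neither CO nor base. Bromide 8 is stannylated with hexamethylditin (Pd(PPh3)4, toluene, 110 °C) to (4R)-5,7-bis(benzyloxy)-4-phenyl-8-(trimethylstannyl)chroman-2-one F1. Commercial 3-[4-(benzyloxy)phenyl]propanoic acid is converted with oxalyl chloride and catalytic DMF in CH2Cl2 into 3-[4-(benzyloxy)phenyl]propanoyl chloride F2. A Stille acylation of F1 with F2 (Pd2(dba)3, tri(2-furyl)phosphine, toluene, 70 °C) then forms the C8–acyl bond under neutral conditions and delivers 11.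

Step 5. Addition of the peracid may be sluggish beside the bromine, the weakened aryl group may lose part of the competition to migration of the methylene carbon, and long reaction times invite peracid attack on the alkoxy-substituted ring. The fallback sets out from 5 and comes back at 8; it moves the oxygen insertion ahead of the halogenation, so the migrating aryl group carries no bromine and the carbonyl group is unhindered. Indanone 5 is oxidised with mCPBA and TsOH·H2O in CH2Cl2 to (4R)-5,7-bis(benzyloxy)-4-phenylchroman-2-one F3. F3 is then brominated with NBS in MeCN at 0 °C. C8 is para to the C5 ether and flanked by the tied-back ring oxygen, whereas C6 lies between two benzyloxy groups, so 8 should result.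

Step 3. Decarbonylation of the acyl rhodium hydride, slow turnover (the alkene is twisted by the neighbouring benzyloxy group and the cationic metal can be parked on one of the many arene rings) and poor facial selectivity with the alpha-aryl alkene are the risks. The fallback sets out from 2 and comes back at 5; it closes the other ring bond (C3–C3a) instead of C1–C2. Aldehyde 2 is treated with (E)-2-phenylethenylmagnesium bromide (THF, −78 °C) to give racemic (E)-1-[2-bromo-3,5-bis(benzyloxy)phenyl]-3-phenylprop-2-en-1-ol F4. MnO2 in CH2Cl2 oxidises it to the 2'-bromochalcone (E)-1-[2-bromo-3,5-bis(benzyloxy)phenyl]-3-phenylprop-2-en-1-one F5. An enantioselective reductive Heck cyclisation, a known route to 3-arylindanones, then joins the aryl carbon to the beta-carbon of the enone and gives 5. Its conditions are Pd(OAc)2, an axially chiral bisphosphine of the MeO-BIPHEP family in the enantiomeric form that leads to (3R), HCO2Na, DMF, 80 °C.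

Further compounds
F1 | step 6 | (4R)-5,7-bis(benzyloxy)-4-phenyl-8-(trimethylstannyl)chroman-2-one | O=C1C[C@H](c2ccccc2)c2c(OCc3ccccc3)cc(OCc3ccccc3)c([Sn](C)(C)C)c2O1
F2 | step 6 | 3-[4-(benzyloxy)phenyl]propanoyl chloride | O=C(Cl)CCc1ccc(OCc2ccccc2)cc1
F3 | step 5 | (4R)-5,7-bis(benzyloxy)-4-phenylchroman-2-one | O=C1C[C@H](c2ccccc2)c2c(OCc3ccccc3)cc(OCc3ccccc3)cc2O1
F4 | step 3 | (E)-1-[2-bromo-3,5-bis(benzyloxy)phenyl]-3-phenylprop-2-en-1-ol (racemic) | OC(/C=C/c1ccccc1)c1cc(OCc2ccccc2)cc(OCc2ccccc2)c1Br
F5 | step 3 | (E)-1-[2-bromo-3,5-bis(benzyloxy)phenyl]-3-phenylprop-2-en-1-one | O=C(/C=C/c1ccccc1)c1cc(OCc2ccccc2)cc(OCc2ccccc2)c1Br
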